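**Plan**

- Retrosynthesis: the lactone carbonyl C2=O is taken back to a methyl acetal, then the O1–C2 bond is cut. This leaves a C3a–C7a epoxide whose C3a carries a C3=C2 methyl enol ether. Further cuts are C2=C3 (Wittig), the two oxirane C–O bonds (epoxidation of an allylic alcohol), C3a–C3 (carbonylation of an enol triflate) and the C6 O–acyl bond.
- Enabling feature (benzofuranone numbering O1, C2, C3, C3a, C4–C7, C7a): the dihydrofuran ring O1–C2–C3=C3a–C7a, fused to the gem-dimethylcyclohexane across C3a–C7a, is the furanoid isomer of that epoxide. Ionising C3a–O gives an allyl cation that ends at the methoxy-bearing C2, which the oxygen left on C7a can reach.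
- Forward order: the carbocycle comes from ketoisophorone, the oxirane is made in step 6, the two-carbon enol ether is attached in step 8, the dihydrofuran closes as the oxirane opens in step 11, and oxidation gives the lactone.
- Stereochemistry: C6 comes from the enzymatic reduction of step 1 (the (4R) carbinol; the later change to S is only a change in substituent ranking). C7a comes from the tartrate-controlled epoxidation of step 6, anti to the C6 oxygen, and its C–O bond is never broken afterwards.

Key step: step 11

Assumption: the Wittig step is expected to give the enol ether as an E/Z mixture; the E isomer is drawn and named, and the mixture is carried on because both isomers ionise to the same kind of cation in step 11.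

**Route**

Step 1
Reactants: 1 ketoisophorone (2,6,6-trimethylcyclohex-2-ene-1,4-dione)
Product: 3 (4R,6R)-actinol [(4R,6R)-4-hydroxy-2,2,6-trimethylcyclohexan-1-one], via (6R)-levodione 2 (not isolated)
Conditions: old yellow enzyme OYE2 (S. cerevisiae), NADP+ (cat.), glucose dehydrogenase, D-glucose, phosphate buffer pH 7, 30 °C; then levodione reductase (C. aquaticum), NAD+ (cat.), same pot, 30 °C
Reagents that add atoms: none
Why: Enzymatic ene-reduction followed by enzymatic ketone reduction, an enzyme pair documented for this substrate: the ene-reductase should reduce the C2=C3 bond from one face to fix the methyl-bearing centre as (R), and the reductase should then reduce only the unhindered C4 carbonyl from the face that gives (4R).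

Step 2
Reactants: 3 (4R,6R)-actinol
Product: 4 (4R,6R)-4-{[tert-butyl(dimethyl)silyl]oxy}-2,2,6-trimethylcyclohexan-1-one
Conditions: tBuMe2SiCl, imidazole, DMF, rt
Reagents that add atoms: tert-butyldimethylsilyl chloride, CC(C)(C)[Si](C)(C)Cl
Why: Imidazole-promoted silylation of a secondary alcohol, which leaves the hindered ketone and both stereocentres untouched.

Step 3
Reactants: 4 silyl ether ketone
Product: 6 (4R)-4-{[tert-butyl(dimethyl)silyl]oxy}-2,6,6-trimethylcyclohex-1-en-1-yl trifluoromethanesulfonate, via lithium enolate 5 (not isolated)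
Conditions: LiN(iPr)2, THF, −78 to 0 °C; then PhNTf2, −78 °C to rt
Reagents that add atoms: N-phenylbis(trifluoromethanesulfonimide), O=S(=O)(N(c1ccccc1)S(=O)(=O)C(F)(F)F)C(F)(F)F
Why: Enolate O-triflation: the ketone can enolise only toward C6 because C2 is quaternary, the silyloxy group is gamma to the carbonyl and cannot be eliminated, and PhNTf2 traps the enolate on oxygen; the C6 centre is erased on purpose while the carbinol centre stays (R).

Step 4
Reactants: 6 enol triflate
Product: 7 methyl (4R)-4-{[tert-butyl(dimethyl)silyl]oxy}-2,6,6-trimethylcyclohex-1-ene-1-carboxylate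
Conditions: Pd(OAc)2 (5 mol %), PPh3 (10 mol %), Et3N, CO (1 atm), MeOH/DMF, 60 °C
Reagents that add atoms: carbon monoxide, [C-]#[O+]; methanol, CO
Why: Palladium-catalysed methoxycarbonylation of an enol triflate (oxidative addition, CO insertion, methanolysis of the acylpalladium), a reaction established for 2,6,6-trimethylcyclohexenyl triflates and tolerant of silyl ethers.

Step 5
Reactants: 7 methyl ester
Product: 8 [(4R)-4-{[tert-butyl(dimethyl)silyl]oxy}-2,6,6-trimethylcyclohex-1-en-1-yl]methanol
Conditions: iBu2AlH (2.5 equiv), CH2Cl2, −78 to 0 °C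
Reagents that add atoms: none
Why: Hydride reduction of a conjugated ester to the allylic alcohol with iBu2AlH, which adds 1,2 and leaves the silyl ether and the alkene alone.

Step 6
Reactants: 8 allylic alcohol
Product: 9 [(1R,4S,6R)-4-{[tert-butyl(dimethyl)silyl]oxy}-2,2,6-trimethyl-7-oxabicyclo[4.1.0]heptan-1-yl]methanol
Conditions: Ti(OiPr)4 (0.2 equiv), D-(−)-diethyl tartrate (0.26 equiv), tBuOOH (2 equiv, anhydrous), 4 Å molecular sieves, CH2Cl2, −20 °C
Reagents that add atoms: tert-butyl hydroperoxide, CC(C)(C)OO
Why: Sharpless asymmetric epoxidation: the primary allylic alcohol binds the titanium tartrate, and the D-(−)-tartrate should deliver the peroxide oxygen to the alkene face that gives (1R,6R), the face anti to the C4 silyloxy group, so that both oxirane stereocentres are set together under reagent control.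

Step 7
Reactants: 9 epoxy alcohol
Product: 10 (1S,4S,6R)-4-{[tert-butyl(dimethyl)silyl]oxy}-2,2,6-trimethyl-7-oxabicyclo[4.1.0]heptane-1-carbaldehyde
Conditions: Pr4N[RuO4] (5 mol %), N-methylmorpholine N-oxide (1.5 equiv), 4 Å molecular sieves, CH2Cl2, rt
Reagents that add atoms: none
Why: Ley–Griffith oxidation of a primary alcohol to the aldehyde under neutral conditions that spare the oxirane and the silyl ether; the formyl group sits on a fully substituted carbon, so nothing can epimerise.

Step 8
Reactants: 10 epoxy aldehyde; 11 (methoxymethyl)triphenylphosphonium chloride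
Product: 12 tert-butyl({(1S,4S,6R)-1-[(E)-2-methoxyethenyl]-2,2,6-trimethyl-7-oxabicyclo[4.1.0]heptan-4-yl}oxy)dimethylsilane
Conditions: 11 (1.5 equiv), KOtBu (1.4 equiv), THF, 0 °C; then 10, 0 °C to rt; Et3N-deactivated silica
Reagents that add atoms: (methoxymethyl)triphenylphosphonium chloride 11, COC[P+](c1ccccc1)(c1ccccc1)c1ccccc1.[Cl-]
Why: Wittig methoxymethylenation with a reactive non-stabilised ylide, suited to a hindered aldehyde that cannot enolise; the basic medium leaves the oxirane intact and the alkene geometry is of no consequence for step 11.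

Step 9
Reactants: 12 silyl-protected epoxy enol ether
Product: 13 (1S,4S,6R)-1-[(E)-2-methoxyethenyl]-2,2,6-trimethyl-7-oxabicyclo[4.1.0]heptan-4-ol
Conditions: Bu4NF (1.5 equiv), THF, 0 °C to rt
Reagents that add atoms: none
Why: Fluoride-induced cleavage of the silyl ether, chosen because basic conditions cannot trigger the acid-sensitive epoxy enol ether.

Step 10
Reactants: 13 epoxy enol ether alcohol; 14 hexadecanoyl (palmitoyl) chloride
Product: 15 (1S,4S,6R)-1-[(E)-2-methoxyethenyl]-2,2,6-trimethyl-7-oxabicyclo[4.1.0]heptan-4-yl hexadecanoate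
Conditions: 14 (1.3 equiv), Et3N (3 equiv), 4-(dimethylamino)pyridine (0.1 equiv), CH2Cl2, 0 °C to rt
Reagents that add atoms: hexadecanoyl chloride 14, CCCCCCCCCCCCCCCC(=O)Cl
Why: Acylation of the secondary alcohol by the acid chloride under 4-(dimethylamino)pyridine catalysis, with excess Et3N keeping the medium basic so that the epoxy enol ether survives; the C4–O bond is not touched and C4 stays (S).

Step 11
Reactants: 15 epoxy enol ether palmitate
Product: 16 (6S,7aR)-2-methoxy-4,4,7a-trimethyl-2,4,5,6,7,7a-hexahydro-1-benzofuran-6-yl hexadecanoate (both C2 anomers)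
Conditions: pyridinium p-toluenesulfonate (0.1 equiv), 4 Å molecular sieves, CH2Cl2, 0 °C to rt; Et3N quench
Reagents that add atoms: none
Why: The pyridinium acid protonates the oxirane oxygen and the C3a–O bond (bicyclic C1–O7) ionises with help from the enol ether, giving a 1-methoxyallyl cation spread over C3a–C3–C2 while the oxygen stays on C7a as a tertiary hydroxyl, which then adds to C2 and returns the proton. The closest known reaction type is the acid-catalysed rearrangement of carotenoid and ionone 5,6-epoxides (1-alkenyl-7-oxabicyclo[4.1.0]heptanes) to their 5,8-furanoid oxides, here run on an alkene that is an enol ether. The one ring formed, the 2,5-dihydrofuran O1–C2–C3=C3a–C7a, closes in a 5-exo-trig mode onto the C2=O+ oxocarbenium unit, from the rotamer that holds C2 on the C7a side and away from the gem-dimethyl group. The only new stereocentre, the acetal carbon C2, is not controlled and need not be, since step 12 removes it, and C7a keeps its configuration because its C–O bond is never broken. The step needs cleavage of the C3a–O rather than the C7a–O bond, which the alkoxy-stabilised allyl cation secures, and it needs ionisation to outrun C-protonation and hydrolysis of the enol ether, which the weak acid, the aprotic solvent and the sieves are meant to secure.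

Step 12
Reactants: 16 methyl acetal
Product: 18 (−)-3-O-palmitoylloliolide [(6S,7aR)-4,4,7a-trimethyl-2-oxo-2,4,5,6,7,7a-hexahydro-1-benzofuran-6-yl hexadecanoate], via lactol 17 (not isolated)
Conditions: CrO3, aq. H2SO4, acetone, 0 °C
Reagents that add atoms: water, O
Why: Jones oxidation: the aqueous acid hydrolyses the allylic methyl acetal to lactol 17 and hexavalent chromium oxidises the lactol to the butenolide, so both anomers of 16 converge, while the ester and the trisubstituted alkene are inert and C7a, whose C–O bond is not labilised, keeps its configuration.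

**Compound list**

1 | ketoisophorone (2,6,6-trimethylcyclohex-2-ene-1,4-dione) | CC1=CC(=O)CC(C)(C)C1=O | starting material
2 | (6R)-levodione [(6R)-2,2,6-trimethylcyclohexane-1,4-dione] | C[C@@H]1CC(=O)CC(C)(C)C1=O | intermediate
3 | (4R,6R)-actinol [(4R,6R)-4-hydroxy-2,2,6-trimethylcyclohexan-1-one] | C[C@@H]1C[C@@H](O)CC(C)(C)C1=O | intermediate
4 | (4R,6R)-4-{[tert-butyl(dimethyl)silyl]oxy}-2,2,6-trimethylcyclohexan-1-one | C[C@@H]1C[C@@H](O[Si](C)(C)C(C)(C)C)CC(C)(C)C1=O | intermediate
5 | lithium (4R)-4-{[tert-butyl(dimethyl)silyl]oxy}-2,6,6-trimethylcyclohex-1-en-1-olate | [Li]OC1=C(C)C[C@@H](O[Si](C)(C)C(C)(C)C)CC1(C)C | intermediate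
6 | (4R)-4-{[tert-butyl(dimethyl)silyl]oxy}-2,6,6-trimethylcyclohex-1-en-1-yl trifluoromethanesulfonate | O=S(=O)(OC1=C(C)C[C@@H](O[Si](C)(C)C(C)(C)C)CC1(C)C)C(F)(F)F | intermediate
7 | methyl (4R)-4-{[tert-butyl(dimethyl)silyl]oxy}-2,6,6-trimethylcyclohex-1-ene-1-carboxylate | COC(=O)C1=C(C)C[C@@H](O[Si](C)(C)C(C)(C)C)CC1(C)C | intermediate
8 | [(4R)-4-{[tert-butyl(dimethyl)silyl]oxy}-2,6,6-trimethylcyclohex-1-en-1-yl]methanol | OCC1=C(C)C[C@@H](O[Si](C)(C)C(C)(C)C)CC1(C)C | intermediate
9 | [(1R,4S,6R)-4-{[tert-butyl(dimethyl)silyl]oxy}-2,2,6-trimethyl-7-oxabicyclo[4.1.0]heptan-1-yl]methanol | CC(C)(C)[Si](C)(C)O[C@H]1CC(C)(C)[C@]2(CO)O[C@]2(C)C1 | intermediate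
10 | (1S,4S,6R)-4-{[tert-butyl(dimethyl)silyl]oxy}-2,2,6-trimethyl-7-oxabicyclo[4.1.0]heptane-1-carbaldehyde | CC(C)(C)[Si](C)(C)O[C@H]1CC(C)(C)[C@]2(C=O)O[C@]2(C)C1 | intermediate
11 | (methoxymethyl)triphenylphosphonium chloride | COC[P+](c1ccccc1)(c1ccccc1)c1ccccc1.[Cl-] | starting material
12 | tert-butyl({(1S,4S,6R)-1-[(E)-2-methoxyethenyl]-2,2,6-trimethyl-7-oxabicyclo[4.1.0]heptan-4-yl}oxy)dimethylsilane | CC(C)(C)[Si](C)(C)O[C@H]1CC(C)(C)[C@]2(/C=C/OC)O[C@]2(C)C1 | intermediate
13 | (1S,4S,6R)-1-[(E)-2-methoxyethenyl]-2,2,6-trimethyl-7-oxabicyclo[4.1.0]heptan-4-ol | O[C@H]1CC(C)(C)[C@]2(/C=C/OC)O[C@]2(C)C1 | intermediate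
14 | hexadecanoyl (palmitoyl) chloride | CCCCCCCCCCCCCCCC(=O)Cl | starting material
15 | (1S,4S,6R)-1-[(E)-2-methoxyethenyl]-2,2,6-trimethyl-7-oxabicyclo[4.1.0]heptan-4-yl hexadecanoate (oxirane anti to the ester) | CCCCCCCCCCCCCCCC(=O)O[C@H]1CC(C)(C)[C@]2(/C=C/OC)O[C@]2(C)C1 | intermediate
16 | (6S,7aR)-2-methoxy-4,4,7a-trimethyl-2,4,5,6,7,7a-hexahydro-1-benzofuran-6-yl hexadecanoate (both C2 anomers) | CCCCCCCCCCCCCCCC(=O)O[C@H]1CC(C)(C)C2=CC(OC)O[C@]2(C)C1 | intermediate
17 | (6S,7aR)-2-hydroxy-4,4,7a-trimethyl-2,4,5,6,7,7a-hexahydro-1-benzofuran-6-yl hexadecanoate (both C2 anomers) | CCCCCCCCCCCCCCCC(=O)O[C@H]1CC(C)(C)C2=CC(O)O[C@]2(C)C1 | intermediate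
18 | (−)-3-O-palmitoylloliolide [(6S,7aR)-4,4,7a-trimethyl-2-oxo-2,4,5,6,7,7a-hexahydro-1-benzofuran-6-yl hexadecanoate] | CCCCCCCCCCCCCCCC(=O)O[C@H]1CC(C)(C)C2=CC(=O)O[C@]2(C)C1 | target

**Summary**

Total step count: 12. Longest linear sequence: 12 steps (1 to 18); the two other starting materials, 11 and 14, enter as bought.

Steps most likely to fail:

Step 11. Protonation of the enol ether at carbon, followed by hydrolysis with adventitious water, may outrun ionisation of the oxirane; ionisation from the rotamer that cannot close may instead lead to ring contraction or proton loss. Fallback, setting out from 15: the enol ether is hydrolysed under neutral conditions (Hg(OAc)2, THF/H2O, 0 °C, then aq. KI) to the β,γ-epoxy aldehyde (1S,4S,6R)-2,2,6-trimethyl-1-(2-oxoethyl)-7-oxabicyclo[4.1.0]heptan-4-yl hexadecanoate F1. 1,8-Diazabicyclo[5.4.0]undec-7-ene in CH2Cl2 then opens the oxirane by E1cB elimination, with base in place of acid and the C7a–O bond again untouched. This gives the γ-hydroxy enal (1S,3R,4Z)-3-hydroxy-3,5,5-trimethyl-4-(2-oxoethylidene)cyclohexyl hexadecanoate F2, which closes to its lactol. The route is rejoined at 17, which is oxidised to 18 under the conditions of step 12.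

Step 6. Oxygen transfer to the hindered tetrasubstituted alkene may be slow on the titanium tartrate, and the face selectivity may fall short or need to be confirmed at 9 before going on. Fallback, setting out from 8: buffered 3-chloroperbenzoic acid (NaHCO3, CH2Cl2, 0 °C) epoxidises the electron-rich alkene without a chiral catalyst. Both face isomers are then expected, 9 and its syn isomer [(1S,4S,6S)-4-{[tert-butyl(dimethyl)silyl]oxy}-2,2,6-trimethyl-7-oxabicyclo[4.1.0]heptan-1-yl]methanol F3; being diastereomers they are separated by chromatography, and the route is rejoined at 9.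

Step 8. Addition of the bulky ylide to an aldehyde flanked by two fully substituted carbons may be sluggish, so that base-induced decomposition competes. Fallback, setting out from 10: a Peterson olefination. (Methoxymethyl)trimethylsilane is lithiated (sBuLi, THF, −78 °C) and the smaller, more nucleophilic carbanion is added to the aldehyde to give the β-hydroxysilane 1-[(1R,4S,6R)-4-{[tert-butyl(dimethyl)silyl]oxy}-2,2,6-trimethyl-7-oxabicyclo[4.1.0]heptan-1-yl]-2-methoxy-2-(trimethylsilyl)ethan-1-ol F4. KH in THF then eliminates the silanolate to give the enol ether, and the route is rejoined at 12.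

Further compounds
F1 | step 11 | (1S,4S,6R)-2,2,6-trimethyl-1-(2-oxoethyl)-7-oxabicyclo[4.1.0]heptan-4-yl hexadecanoate | CCCCCCCCCCCCCCCC(=O)O[C@H]1CC(C)(C)[C@]2(CC=O)O[C@]2(C)C1
F2 | step 11 | (1S,3R,4Z)-3-hydroxy-3,5,5-trimethyl-4-(2-oxoethylidene)cyclohexyl hexadecanoate | CCCCCCCCCCCCCCCC(=O)O[C@H]1CC(C)(C)/C(=C/C=O)[C@@](O)(C)C1
F3 | step 6 | [(1S,4S,6S)-4-{[tert-butyl(dimethyl)silyl]oxy}-2,2,6-trimethyl-7-oxabicyclo[4.1.0]heptan-1-yl]methanol | CC(C)(C)[Si](C)(C)O[C@H]1CC(C)(C)[C@@]2(CO)O[C@@]2(C)C1
F4 | step 8 | 1-[(1R,4S,6R)-4-{[tert-butyl(dimethyl)silyl]oxy}-2,2,6-trimethyl-7-oxabicyclo[4.1.0]heptan-1-yl]-2-methoxy-2-(trimethylsilyl)ethan-1-ol (mixture at the two side-chain carbons) | CC(C)(C)[Si](C)(C)O[C@H]1CC(C)(C)[C@]2(C(O)C(OC)[Si](C)(C)C)O[C@]2(C)C1
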